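**Retrosynthetic overview**
- The target is reached by trans-hydrolysis at C5 of a 5,6-vinyl epoxide that already carries both benzoates.
- The C2 oxygen (β face, hindered by the neighbouring CH2OBz) is delivered intramolecularly by a suprafacial selenoxide [2,3]-shift from C4, then benzoylated.
- The C4 carbinol comes from 1,2-reduction of a syn-epoxy enone.
- The syn-epoxy enone comes from an organocatalytic desymmetrising epoxidation of an achiral para-quinol; this is the only asymmetric step.
- The para-quinol comes from oxidative dearomatisation of 4-hydroxybenzyl benzoate. The carbocycle is the original benzene ring; the only ring formed is the oxirane, which is opened in the last step.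

Target: [(1S,2S,5R,6S)-2-(benzoyloxy)-1,5,6-trihydroxycyclohex-3-en-1-yl]methyl benzoate.

Convention: ring carbons carry the target locants (C1 quaternary carbinol carbon, C2 the carbon that ends as the secondary benzoate, C3=C4 the final alkene, then C5, C6). α is the ring face of the tertiary OH, β the face of the CH2OBz group; absolute configuration is as in the SMILES.

The cinchona amine salt is defined as the pseudo-enantiomer selecting the enone arm that gives the enantiomer drawn.

**Step 1**
Reactants: 1 4-hydroxybenzyl alcohol; 2 benzoyl chloride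
Product: 3 4-hydroxybenzyl benzoate
Conditions: BzCl (1.0 equiv), 2,4,6-collidine, THF/CH2Cl2, −78 → −20 °C
Reagents that add atoms: benzoyl chloride, O=C(Cl)c1ccccc1
Why: Chemoselective O-acylation via the acylpyridinium: with a weak hindered base the phenol stays protonated and is a far poorer nucleophile than the primary benzylic alcohol; no stereocentre.

**Step 2**
Reactants: 3 4-hydroxybenzyl benzoate
Product: 4 (1-hydroxy-4-oxocyclohexa-2,5-dien-1-yl)methyl benzoate
Conditions: PhI(OAc)2 (1.1 equiv), MeCN/H2O 4:1, 0 °C, 20 min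
Reagents that add atoms: water, O
Why: Hypervalent-iodine oxidative dearomatisation of a 4-substituted phenol: water traps the phenoxenium-type intermediate at the para position to give the achiral para-quinol, and the acidic medium keeps the benzylic benzoate from ionising.

**Step 3**
Reactants: 4 (1-hydroxy-4-oxocyclohexa-2,5-dien-1-yl)methyl benzoate
Product: 5 5α,6α-epoxy-1α-hydroxy-1β-(benzoyloxymethyl)cyclohex-2-en-4-one
Conditions: 9-amino-9-deoxy-epi-quinine·2 CF3CO2H or 9-amino-9-deoxy-epi-quinidine·2 CF3CO2H (10 mol %, pseudo-enantiomer chosen for 5 as drawn), 50% aq. H2O2 (1.3 equiv), 1,4-dioxane, 30 °C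
Reagents that add atoms: hydrogen peroxide, OO
Why: Proposed new method: desymmetrising iminium-type Weitz–Scheffer epoxidation of a free para-quinol. The primary amine condenses with the dienone carbonyl and its protonated quinuclidine hands H2O2 to the β-carbon of the adjacent enone arm with a fixed local sense. The substrate fixes the face (peroxide enters syn to the hydrogen-bonding tertiary OH and anti to the larger CH2OBz), so only one of the two enantiotopic arms satisfies both demands. Ring closure of the β-peroxy enamine gives the 5α,6α-epoxide, setting C5 and C6 and making C1 stereogenic; a second epoxidation is mismatched and slow. Closest known reaction type: cinchona primary-amine-salt-catalysed asymmetric H2O2 epoxidation of simple cyclic enones, not shown on cross-conjugated para-quinol dienones or as a desymmetrisation.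

**Step 4**
Reactants: 5 5α,6α-epoxy-1α-hydroxy-1β-(benzoyloxymethyl)cyclohex-2-en-4-one
Product: 6 5α,6α-epoxy-1β-(benzoyloxymethyl)cyclohex-2-ene-1α,4α-diol
Conditions: NaBH4, CeCl3·7H2O, MeOH, −78 °C
Reagents that add atoms: none
Why: Luche 1,2-reduction: hydride adds to the flat epoxy enone from the β face, anti to the epoxide oxygen and the tertiary OH, giving the 4α-alcohol cis to the epoxide; benzoate and epoxide are inert at −78 °C.

**Step 5**
Reactants: 6 5α,6α-epoxy-1β-(benzoyloxymethyl)cyclohex-2-ene-1α,4α-diol
Product: 10 5α,6α-epoxy-1β-(benzoyloxymethyl)cyclohex-3-ene-1α,2β-diol, via 4β-phenylselanyl epoxy alcohol 7 (not isolated), via 4β-selenoxide 8 (not isolated), via 2β-selenenate ester 9 (not isolated)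
Conditions: N-(phenylseleno)phthalimide, PBu3, THF, −20 °C → rt; then 30% H2O2, pyridine, 0 °C → rt
Reagents that add atoms: hydrogen peroxide, OO
Why: Grieco-type selenide formation (SN2 inversion, 4α-OH → 4β-SePh) followed by selenoxide [2,3]-sigmatropic rearrangement, which is suprafacial and so places oxygen on the β face of C2 (trans to the tertiary OH) as the alkene moves to C3=C4; the selenenate is hydrolysed in the pot.

**Step 6**
Reactants: 10 5α,6α-epoxy-1β-(benzoyloxymethyl)cyclohex-3-ene-1α,2β-diol; 2 benzoyl chloride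
Product: 11 2β-benzoyloxy-5α,6α-epoxy-1α-hydroxy-1β-(benzoyloxymethyl)cyclohex-3-ene
Conditions: BzCl (1.2 equiv), Et3N, DMAP (cat.), CH2Cl2, −20 → 0 °C
Reagents that add atoms: benzoyl chloride, O=C(Cl)c1ccccc1
Why: DMAP-catalysed acylation: only the secondary C2 hydroxyl reacts because the other free OH is tertiary, and the amine buffer spares the vinyl epoxide; no stereocentre is touched.

**Step 7**
Reactants: 11 2β-benzoyloxy-5α,6α-epoxy-1α-hydroxy-1β-(benzoyloxymethyl)cyclohex-3-ene
Product: 12 [(1S,2S,5R,6S)-2-(benzoyloxy)-1,5,6-trihydroxycyclohex-3-en-1-yl]methyl benzoate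
Conditions: HClO4 (cat.), THF/H2O 3:1, 0 °C → rt
Reagents that add atoms: water, O
Why: Acid-catalysed anti-opening of a vinyl epoxide: water attacks the allylic C5 with inversion, giving the 5β-OH trans to the retained 6α-OH; C6, flanked by the quaternary carbinol, is not attacked.

**Compound list**
1 | 4-hydroxybenzyl alcohol | OCc1ccc(O)cc1 | starting material
2 | benzoyl chloride | O=C(Cl)c1ccccc1 | starting material
3 | 4-hydroxybenzyl benzoate | O=C(OCc1ccc(O)cc1)c1ccccc1 | intermediate
4 | (1-hydroxy-4-oxocyclohexa-2,5-dien-1-yl)methyl benzoate (achiral para-quinol) | O=C1C=CC(O)(COC(=O)c2ccccc2)C=C1 | intermediate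
5 | 5α,6α-epoxy-1α-hydroxy-1β-(benzoyloxymethyl)cyclohex-2-en-4-one (epoxide cis to the tertiary OH) | O=C(OC[C@@]1(O)C=CC(=O)[C@@H]2O[C@H]12)c1ccccc1 | intermediate
6 | 5α,6α-epoxy-1β-(benzoyloxymethyl)cyclohex-2-ene-1α,4α-diol (all three ring oxygens on the α face) | O=C(OC[C@@]1(O)C=C[C@H](O)[C@@H]2O[C@H]12)c1ccccc1 | intermediate
7 | 5α,6α-epoxy-1α-hydroxy-4β-(phenylselanyl)-1β-(benzoyloxymethyl)cyclohex-2-ene | O=C(OC[C@@]1(O)C=C[C@@H]([Se]c3ccccc3)[C@@H]2O[C@H]12)c1ccccc1 | intermediate
8 | Se-oxide of 7 (4β-phenylseleninyl, mixture at selenium) | O=C(OC[C@@]1(O)C=C[C@@H]([Se](=O)c3ccccc3)[C@@H]2O[C@H]12)c1ccccc1 | intermediate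
9 | 5α,6α-epoxy-1α-hydroxy-2β-(phenylselanyloxy)-1β-(benzoyloxymethyl)cyclohex-3-ene (selenenate ester) | O=C(OC[C@@]1(O)[C@@H](O[Se]c3ccccc3)C=C[C@@H]2O[C@H]12)c1ccccc1 | intermediate
10 | 5α,6α-epoxy-1β-(benzoyloxymethyl)cyclohex-3-ene-1α,2β-diol (trans-diol) | O=C(OC[C@@]1(O)[C@@H](O)C=C[C@@H]2O[C@H]12)c1ccccc1 | intermediate
11 | 2β-benzoyloxy-5α,6α-epoxy-1α-hydroxy-1β-(benzoyloxymethyl)cyclohex-3-ene | O=C(OC[C@@]1(O)[C@@H](OC(=O)c3ccccc3)C=C[C@@H]2O[C@H]12)c1ccccc1 | intermediate
12 | [(1S,2S,5R,6S)-2-(benzoyloxy)-1,5,6-trihydroxycyclohex-3-en-1-yl]methyl benzoate (1α-OH, 2β-OBz, 5β-OH, 6α-OH) | O=C(OC[C@@]1(O)[C@@H](OC(=O)c2ccccc2)C=C[C@@H](O)[C@@H]1O)c1ccccc1 | target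

**Step count**
Total steps: 7. Longest linear sequence: 7 steps, from 1 to 12.

**Three steps most likely to fail**

Step 3 (the proposed new desymmetrising epoxidation) may stall or give low enantio- or diastereoselectivity. The fallback uses known chemistry, sets out from 4 and rejoins at 6. Compound 4 is epoxidised without a chiral catalyst (30% H2O2, Na2CO3 cat., THF/H2O, 0 °C; hydroxyl-directed Weitz–Scheffer epoxidation syn to the tertiary OH). This gives 5 as a racemate, that is, together with the mirror-image epoxy enone F1. Luche reduction as in step 4 gives 6 together with the mirror-image epoxy diol F2. Acylative kinetic resolution with a chiral isothiourea (HyperBTM 2 mol %, (iPrCO)2O 0.55 equiv, iPr2NEt, CHCl3, −30 °C; catalyst enantiomer chosen so that the mirror-image alcohol reacts fast) converts F2 into the 4-O-isobutyrate of the mirror-image diol F3. Unreacted 6 is separated by chromatography.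

Step 4 depends on hydride entering anti to the epoxide; the facial preference of this epoxy enone is not certain. The fallback sets out from 5 and rejoins at 6. If the reduction gives mainly the 4β-hydroxy epimer F4, it is inverted by a Mitsunobu reaction (ClCH2CO2H, PPh3, DIAD, THF, 0 °C) to the 4α-chloroacetate F5. Mild methanolysis (K2CO3 cat., MeOH, 0 °C), which leaves the benzoate intact, then gives 6.

Step 5 requires a clean SN2 displacement at an allylic carbinol next to an epoxide; SN2' attack or ion-pair return would erode the configuration that the [2,3]-shift passes on to C2. The fallback sets out from 6 and rejoins at 10. Step 5 is run as written and the product is taken as 10 mixed with the 2α-hydroxy epimer F6. The mixture is oxidised (MnO2, CH2Cl2, rt; allylic alcohol oxidation) to the single 2-ketone F7. Hydroxyl-directed reduction with Me4NBH(OAc)3 (MeCN/AcOH, −30 °C), with hydride delivered on the α face from boron bound to the tertiary OH, returns only the trans-diol 10.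

**Further compounds**
F1 | step 3 | mirror image of 5 (ent-5α,6α-epoxy enone) | O=C(OC[C@]1(O)C=CC(=O)[C@H]2O[C@@H]12)c1ccccc1
F2 | step 3 | mirror image of 6 (ent-epoxy diol) | O=C(OC[C@]1(O)C=C[C@@H](O)[C@H]2O[C@@H]12)c1ccccc1
F3 | step 3 | 4-O-isobutyrate of the mirror image of 6 | O=C(OC[C@]1(O)C=C[C@@H](OC(=O)C(C)C)[C@H]2O[C@@H]12)c1ccccc1
F4 | step 4 | 5α,6α-epoxy-1β-(benzoyloxymethyl)cyclohex-2-ene-1α,4β-diol (C4 epimer of 6) | O=C(OC[C@@]1(O)C=C[C@@H](O)[C@@H]2O[C@H]12)c1ccccc1
F5 | step 4 | 4α-chloroacetate of 6 | O=C(OC[C@@]1(O)C=C[C@H](OC(=O)CCl)[C@@H]2O[C@H]12)c1ccccc1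
F6 | step 5 | 5α,6α-epoxy-1β-(benzoyloxymethyl)cyclohex-3-ene-1α,2α-diol (C2 epimer of 10) | O=C(OC[C@@]1(O)[C@H](O)C=C[C@@H]2O[C@H]12)c1ccccc1
F7 | step 5 | 5α,6α-epoxy-1α-hydroxy-1β-(benzoyloxymethyl)cyclohex-3-en-2-one | O=C(OC[C@@]1(O)C(=O)C=C[C@@H]2O[C@H]12)c1ccccc1
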